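The flask holds more D than Q and J together, and the meeting began from that comparison.

| setting | violet | teal | red | flask |
|---|---|---|---|---|
| Q | 0.40 M | 0.40 M | 0.60 M | 0.40 M |
| D | 0.48 M (fed, over 2.0 h) | 1.1 M (fed, over 2.0 h) | 0.72 M (fed, over 2.0 h) | 0.720 M (fed, over 2.0 h) |
| J | 0.040 M | 0.040 M | 0.040 M | 0.0400 M |
| remark | run made earlier; the fed solution adds 0.20 times the starting volume | run made earlier; the fed solution adds 0.20 times the starting volume | run made earlier; the fed solution adds 0.20 times the starting volume | the fed solution adds 0.20 times the starting volume |
| time |  |  |  | 20 h |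

| run | time / h | Q / % | E / % | X / % | L / % |
|---|---|---|---|---|---|
| violet | 3.00 | 14.3 | 80.5 | 3.2 | 0.4 |
| violet | 8.00 | 2.3 | 95.6 | 1.0 | 0 |
| violet | 15.0 | 3.0 | 97.1 | 1.9 | 0.2 |
| violet | 25.0 | 0 | 97.8 | 1.9 | 0 |
| teal | 6.00 | 0.7 | 97.6 | 3.0 | 0 |
| teal | 12.0 | 0.7 | 98.2 | 2.9 | 0 |
| teal | 20.0 | 1.8 | 96.7 | 3.0 | 0 |
| teal | 25.0 | 3.5 | 98.8 | 0.6 | 0 |
| red | 6.00 | 1.7 | 93.3 | 3.0 | 0 |
| red | 12.0 | 0 | 97.8 | 3.1 | 0.5 |
| red | 20.0 | 0 | 96.6 | 2.8 | 0 |
| red | 25.0 | 0 | 95.8 | 3.4 | 0.5 |

(standard deviation of a reading: 1 percentage point)

- a species is counted by the Q in it: one X counts as two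
- charges are per starting volume, the dose included; the dosed solution carries all of it
- the analysis behind the earlier runs scatters by 1 percentage point, standard deviation
- in a conversion J counts as not yet reacted
- the reaction counts as stopped when no species that holds the Q and J together changes by six tenths of a point or more over the second half of the time
- a reading of Q is of its free form alone

- which holds at 20 h: what has brought the reaction to rest, or that it has not come to rest (J counts as not reacted) (forward and back rates have come level / all of Q has reacted / it is still moving / D has run out first)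
- part of the Q and J together gone at 20 h
- the E standing at 20 h, as a percentage of the Q and J together charged
- the X standing at 20 h, as a percentage of the Q and J together charged

The chair proposed one number. The flask's cover is 1.64: the whole D charge as a multiple of the Q and J charge together. She said that if each unit of Q and J takes one D, a cover below one makes D the limiting reagent.

The analyst then set the earlier runs beside it. Violet has a cover of 1.09 and teal one of 2.50. At 25.0 h, E reads 97.8% in violet and 98.8% in teal. He noted that this gap of 1 percentage point is the size of the scatter, 1 point. So he read violet's cover as enough for violet's Q and J.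

The process chemist turned to red, whose cover of 1.12 is lower than the flask's. Q reads 0% in red at 12.0 h, earlier than the asked time. She therefore expected the flask's Q to be used up with D to spare.

The meeting committed to one reckoning of its own. If each unit takes one D, the flask should keep about 38.9% of its D.

The forecast gave all of Q has reacted, with 99.5% gone, E at 97% and X at 2.7%, and it said: “D is in excess, so it can't run out.”

The flask's outcome at 20 h is this: all of Q has reacted. Of Q and J together, >99.9% is gone, E stands at 97.6% and X at 2.37%.

    Q + D ⇌ L (K = 0.470 M⁻¹, k = 0.340 M⁻¹ h⁻¹)
    Q + L → X (k = 2.70 M⁻¹ h⁻¹)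
    Q ⇌ J (K = 0.0430, k = 16.0 h⁻¹)
    D + J → E (k = 150 M⁻¹ h⁻¹)

Q reaches E through J: with the passing of Q into J taken away, the flask's E stands at 9.09% against 97.6%. Each E holds one D, as does each X, which counts as two, and 40% of the flask's D stands at 20.0 h. The neighbour flask with a quarter of the D has a cover of 0.409, below one. In that neighbour D has fallen to 0% at the asked time, and its E stands at 39.9%.

(The earlier runs and the new flask stem from a simulated flask for an exercise; scatter was added.)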